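Read the substrate column of the cedar run as a clock, and ask when it reaches half.

| flask | substrate | reagent | scavenger | free catalyst | added ligand | remark | time |
|---|---|---|---|---|---|---|---|
| cedar | 0.20 M | 0.30 M | 0.24 M | 0.10 mM | 0.52 mM | run made earlier |  |
| ochre | 0.20 M | 0.300 M | 0.240 M | 0.10 mM | 0.26 mM |  | 8.0 min |
| blue | 0.20 M | 0.300 M | 0.240 M | 0.10 mM | 0.26 mM |  | 15 min |
| teal | 0.20 M | 0.300 M | 0.240 M | 0.10 mM | 0.26 mM |  | 30 min |

cedar run (percent of the substrate charged)

| time / s | catalyst intermediate B / % | target / % | catalyst intermediate C / % | substrate / % |
|---|---|---|---|---|
| 10.0 | 0.3 | 1.5 | 0 | 99.0 |
| 12.0 | 0 | 1.7 | 0.2 | 98.1 |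
| 20.0 | 0.4 | 2.9 | 0 | 97.0 |
| 30.0 | 0 | 4.0 | 0 | 96.2 |
| 50.0 | 0 | 5.9 | 0.4 | 94.6 |

(scatter of a reading: 0.3 percentage points)

- which of these there is most of at the end, counted by the substrate in it, ochre (substrate / catalyst intermediate C / catalyst intermediate B / target)
- which of these there is most of at the end, counted by the substrate in it, blue (substrate / catalyst intermediate C / catalyst intermediate B / target)
- which of these there is most of at the end, counted by the substrate in it, teal (substrate / catalyst intermediate C / catalyst intermediate B / target)
- amount of the one of these that there is most of at the end, in percent of the substrate charged, ochre
- amount of the one of these that there is most of at the end, in percent of the substrate charged, blue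
- amount of the one of these that there is most of at the end, in percent of the substrate charged, teal

- what is said of released group includes idle adduct
- candidate steps: catalyst intermediate C -> free catalyst + target; reagent + free catalyst -> catalyst intermediate A; 2 free catalyst -> spent catalyst; substrate + catalyst intermediate A -> catalyst intermediate B; catalyst intermediate B <-> released group + catalyst intermediate C; scavenger + released group -> scavenged by-product; reagent + released group <-> idle adduct; free catalyst + added ligand <-> idle complex
- no earlier run changes the charge of added ligand; that part of a forecast is a guess

**Why watch substrate and target?** The catalyst charge is 0.0500% of the substrate charge, so the catalyst forms can hold no more than that share of it, and target is what substrate has lost.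

**What rate do you integrate?** I take d[substrate]/dt = −k[substrate], treating the catalyst forms and reagent as steady (pseudo-first-order). Then [substrate] falls from its charge as exp(−k·t). The constant k, the substrate clock, is the logarithm of the ratio of two substrate readings divided by the time between them. The last two cedar readings give 0.0503 /min.

**How firm is that?** It is rough. Each reading carries 0.3 percentage points, and the two differ by 1.6 points.

**What does the clock answer?** Substrate and target are equal at the half-time, the natural log of 2 divided by k, which is 13.8 min. That is later than ochre's 8.0 min and earlier than blue's 15 min. So I commit to substrate in ochre at 66.9%, and to target in blue and teal, reaching 77.9% in teal.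

**But ligand is halved, and the rate is falling. Why keep k?** Cedar's target gains 1.5% in the first 10.0 s but 1.9 points over the last 20.0 s, a slower rate. A k that falls further lengthens the half-time. If the catalyst sits bound as idle complex, [free catalyst] goes as the inverse of [added ligand], so with cedar's ligand at twice the new charge, k doubles and the half-time shortens. No earlier run varies ligand, so I leave k unchanged, and that is a guess.

The forecast differs from my reckoning. It names substrate for ochre, blue and teal, at 82%, 79% and 76%, and says “The slowing fits loss of catalyst by the second-order step”.

The flasks give substrate at 73.9% in ochre, substrate at 61.9% in blue and target at 59.8% in teal.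

    catalyst intermediate C → free catalyst + target (k = 1070 /s)
    reagent + free catalyst → catalyst intermediate A (k = 46.7 /M/s)
    2 free catalyst → spent catalyst (k = 13.2 /M/s)
    substrate + catalyst intermediate A → catalyst intermediate B (k = 64.1 /M/s)
    catalyst intermediate B ⇌ released group + catalyst intermediate C (K = 0.0780 M, k = 7.61 /s)
    scavenger + released group → scavenged by-product (k = 2.31 /M/s)
    reagent + released group ⇌ idle adduct, settled at all times (K = 127 /M)
    free catalyst + added ligand ⇌ idle complex (K = 83200 /M, k = 167 /M/s)

Teal's whole-run clock is 0.0304 /min, slower than the 0.0503 /min read from the cedar tail, and by that clock teal's half-time is 22.8 min, shorter than its 30 min. Now take the neighbouring flask, which is teal with 6.5 × 10⁻⁵ M of added ligand instead of 0.26 mM. Scaling teal's clock by the inverse of [added ligand] gives 0.121 /min, and so 2.62% substrate at 30 min. That neighbouring flask holds 98.1% target and 1.91% substrate, with 23.2% of its catalyst in idle complex against teal's 78.7%.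

Readings and results stem from a simulated flask for substances that don't exist.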